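**Plan**

1. Labels: ring O1–O2–C3–C4–C5; C3 carries CH3 and CH2CO2H, C5 carries CH3 and the chain C1'–C12' (methyls on C2' and C4', phenyl on C12').
2. Cuts: CO2H from the CH2OH of a hydroxyethyl arm; both ring C–O bonds (O2–C3, O1–C5) from one H2O2 that opens an oxetane at C3 and a C1'–C5 epoxide at C5; the epoxide from an (E)-C1'=C5 alkene; C1'–C2' from the union of a C2' boronic ester with a C1' alkenyllithium; the chain from stepwise boronic ester homologation.
3. Enabling feature: C2' is a methyl-branched sp3 carbon that can hold boron with fixed configuration, and C1' is a CH2 between C2' and the quaternary peroxy carbon C5, so C1'=C5 can be the alkene the union creates; two nucleophilic carbons (C–B, C–Li) are joined because selenation of the boronate reverses the polarity of C1'.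
4. Forward order: chain fragment B (steps 1–4), oxetanyl alkenyl iodide fragment A (steps 5–10), union (11), epoxidation (12), dioxolane ring by double ring-opening (13), removal of the C1' oxygen (14–16), oxidation to the acid (17).
5. Stereochemistry: C4' and C2' from two sparteine-controlled lithiation–borylations (reagent control), C2' carried through the union with retention; C3 from Sharpless epoxidation and C5 from Shi epoxidation, each inverted once when the peroxide oxygens enter, which gives the cis (3R,5R) ring.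
6. Helpers: boron and selenium leave during the union; the C1' hydroxyl left by the epoxide is removed by radical deoxygenation.

Key step: step 11

Remark: the centres are taken as drawn (3R,5R in the ring, 2'S,4'R in the chain); CIP priorities shift when neighbours change, so some descriptors of untouched centres differ between intermediates, and the SMILES are the reference.

Step 1
Reactants: 1 (8-bromooctyl)benzene
Product: 2 4,4,5,5-tetramethyl-2-(8-phenyloctyl)-1,3,2-dioxaborolane
Conditions: B2pin2, CuI (10 mol %), PPh3, LiOMe, DMF, rt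
Reagents that add atoms: bis(pinacolato)diboron, CC1(C)OB(OC1(C)C)B1OC(C)(C)C(C)(C)O1
Why: Copper-catalysed borylation of an unactivated primary alkyl bromide is general and leaves the arene untouched; no stereocentre is formed.

Step 2
Reactants: 2 4,4,5,5-tetramethyl-2-(8-phenyloctyl)-1,3,2-dioxaborolane
Product: 4 4,4,5,5-tetramethyl-2-[(2R)-10-phenyldecan-2-yl]-1,3,2-dioxaborolane, via boronate complex 3 (not isolated)
Conditions: ethyl 2,4,6-triisopropylbenzoate, s-BuLi, (−)-sparteine, Et2O, −78 °C; then 2, −78 °C; then reflux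
Reagents that add atoms: ethyl 2,4,6-triisopropylbenzoate, CCOC(=O)c1c(C(C)C)cc(C(C)C)cc1C(C)C
Why: Sparteine-mediated lithiation–borylation: s-BuLi/(−)-sparteine should give the (S)-lithiated ester, which adds to boron with retention and then undergoes a 1,2-shift of the phenyloctyl group with inversion at the carbenoid carbon, so C4' is set by reagent control.

Step 3
Reactants: 4 4,4,5,5-tetramethyl-2-[(2R)-10-phenyldecan-2-yl]-1,3,2-dioxaborolane
Product: 6 4,4,5,5-tetramethyl-2-[(2S)-2-methyl-10-phenyldecyl]-1,3,2-dioxaborolane, via boronate complex 5 (not isolated)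
Conditions: BrCH2Cl, n-BuLi, Et2O, −78 °C to rt
Reagents that add atoms: bromochloromethane, ClCBr
Why: Matteson homologation: chloromethyllithium made in the flask adds to boron and the secondary alkyl group shifts to the CH2 carbon with retention, so C4' is untouched.

Step 4
Reactants: 6 4,4,5,5-tetramethyl-2-[(2S)-2-methyl-10-phenyldecyl]-1,3,2-dioxaborolane
Product: 8 4,4,5,5-tetramethyl-2-[(2S,4R)-4-methyl-12-phenyldodecan-2-yl]-1,3,2-dioxaborolane (fragment B), via boronate complex 7 (not isolated)
Conditions: ethyl 2,4,6-triisopropylbenzoate, s-BuLi, (+)-sparteine, Et2O, −78 °C; then 6, −78 °C; then reflux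
Reagents that add atoms: ethyl 2,4,6-triisopropylbenzoate, CCOC(=O)c1c(C(C)C)cc(C(C)C)cc1C(C)C
Why: Second lithiation–borylation with (+)-sparteine, whose (R)-lithiated ester should give the boron-bearing C2' centre in the S configuration by the same retention/inversion sequence, under reagent control and independent of the existing centre, which secures the anti-1,3-dimethyl pattern.

Step 5
Reactants: 9 (2E)-4-chloro-3-methylbut-2-en-1-yl acetate
Product: 10 (2E)-3-methyl-6-(trimethylsilyl)hex-2-en-5-yn-1-yl acetate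
Conditions: Me3SiC≡CH, CuI (cat.), K2CO3, NaI, DMF, rt
Reagents that add atoms: ethynyltrimethylsilane, C#C[Si](C)(C)C
Why: Copper-acetylide substitution of a primary allylic chloride (skipped-enyne synthesis) should occur at the unhindered CH2Cl carbon and keep the (E)-alkene and the acetate.

Step 6
Reactants: 10 (2E)-3-methyl-6-(trimethylsilyl)hex-2-en-5-yn-1-yl acetate
Product: 11 (2E)-3-methylhex-2-en-5-yn-1-ol
Conditions: K2CO3, MeOH, rt
Reagents that add atoms: none
Why: Methanolysis removes the acetate and the alkynyl silyl group in one operation.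

Step 7
Reactants: 11 (2E)-3-methylhex-2-en-5-yn-1-ol
Product: 12 [(2S,3S)-3-methyl-3-(prop-2-yn-1-yl)oxiran-2-yl]methanol
Conditions: Ti(O-i-Pr)4 (cat.), L-(+)-diethyl tartrate (cat.), t-BuOOH, 4 Å molecular sieves, CH2Cl2, −20 °C
Reagents that add atoms: tert-butyl hydroperoxide, CC(C)(C)OO
Why: Sharpless asymmetric epoxidation of an (E)-3-methylallylic alcohol with the L-(+)-tartrate catalyst should give the (2S,3S)-epoxy alcohol (as with geraniol), which fixes the future ring carbon C3 before its later inversion; the isolated alkyne is not a substrate.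

Step 8
Reactants: 12 [(2S,3S)-3-methyl-3-(prop-2-yn-1-yl)oxiran-2-yl]methanol
Product: 13 (3S)-3-methylhex-5-yne-1,3-diol
Conditions: NaAlH2(OCH2CH2OCH3)2, THF, 0 °C
Reagents that add atoms: none
Why: Hydroxyl-directed reductive opening of a 2,3-epoxy alcohol: the aluminium alkoxide delivers hydride to C2, so the tertiary C–O bond and its configuration are kept and the 1,3-diol results.

Step 9
Reactants: 13 (3S)-3-methylhex-5-yne-1,3-diol
Product: 15 (3S,5E)-6-iodo-3,5-dimethylhex-5-ene-1,3-diol, via alkenylalane 14 (not isolated)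
Conditions: AlMe3 (excess), Cp2ZrCl2, CH2Cl2, 0 °C to rt; then I2, THF, −30 °C
Reagents that add atoms: trimethylaluminium, C[Al](C)C; iodine, [I][I]
Why: Negishi zirconium-catalysed carboalumination adds methyl and aluminium syn across the terminal alkyne with methyl on the internal carbon, and iodinolysis with retention gives the (E)-alkenyl iodide; the diol is carried as its aluminium alkoxide.

Step 10
Reactants: 15 (3S,5E)-6-iodo-3,5-dimethylhex-5-ene-1,3-diol
Product: 17 (2S)-2-[(2E)-3-iodo-2-methylprop-2-en-1-yl]-2-methyloxetane (fragment A), via tosylate 16 (not isolated)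
Conditions: 4-MeC6H4SO2Cl, Et3N, 4-(dimethylamino)pyridine (cat.), CH2Cl2, 0 °C; then KOt-Bu, THF, 0 °C to rt
Reagents that add atoms: none
Why: Selective sulfonylation of the primary hydroxyl followed by 4-exo-tet Williamson closure by the tertiary alkoxide gives the 2,2-disubstituted oxetane with retention, since the tertiary C–O bond is not broken.

Step 11
Reactants: 17 (2S)-2-[(2E)-3-iodo-2-methylprop-2-en-1-yl]-2-methyloxetane; 8 4,4,5,5-tetramethyl-2-[(2S,4R)-4-methyl-12-phenyldodecan-2-yl]-1,3,2-dioxaborolane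
Product: 22 (2S)-2-methyl-2-[(2E,4S,6R)-2,4,6-trimethyl-14-phenyltetradec-2-en-1-yl]oxetane, via alkenyllithium 18 (not isolated), via boronate complex 19 (not isolated), via selenide 20 (not isolated), via selenoxide 21 (not isolated)
Conditions: 17, t-BuLi (2 equiv), THF, −78 °C; then 8, −78 °C; then PhSeCl, −78 °C; then 3-chloroperbenzoic acid, −45 °C
Reagents that add atoms: none
Why: t-BuLi converts 17 into the (E)-alkenyllithium 18 with retention, and 18 adds to the boron of 8 to give the boronate 19. PhSeCl attacks the alkene at C5 and the C2' group shifts from boron to C1' anti to selenium with retention at the migrating carbon (selenide 20); oxidation to the selenoxide 21 lets its oxygen bind boron, and boron and selenium leave syn to give the (E)-alkene. The closest known reaction type is the Zweifel olefination of secondary boronic esters in its selenium-mediated syn-elimination form. No ring is closed and no new stereocentre is formed: C2' keeps the configuration set in step 4 because the 1,2-shift is concerted and retentive at the migrating carbon. The step needs a single alkene geometry, which the anti-migration/syn-elimination pair secures from the geometrically pure alkenyllithium, and chemoselectivity, which is secured because the oxetane is inert to organolithiums at −78 °C without a Lewis acid, the lithium of 18 is trans to the oxetanylmethyl group, and the selenide is oxidised faster than the new alkene. Two carbons that are both nucleophiles (C–B and C–Li) are joined because selenation of the boronate makes C1' the electrophilic terminus.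

Step 12
Reactants: 22 (2S)-2-methyl-2-[(2E,4S,6R)-2,4,6-trimethyl-14-phenyltetradec-2-en-1-yl]oxetane
Product: 23 (2R)-2-methyl-2-({(2R,3R)-2-methyl-3-[(2S,4R)-4-methyl-12-phenyldodecan-2-yl]oxiran-2-yl}methyl)oxetane
Conditions: 1,2:4,5-di-O-isopropylidene-β-D-erythro-2,3-hexodiulo-2,6-pyranose (30 mol %), KHSO5 (as 2KHSO5·KHSO4·K2SO4), K2CO3, Bu4NHSO4, MeCN/CH2(OMe)2/aq. Na2B4O7 buffer, 0 °C
Reagents that add atoms: potassium peroxymonosulfate, [K+].[O-]S(=O)(=O)OO
Why: Shi epoxidation: the dioxirane of the D-fructose-derived ketone should epoxidise the (E)-trisubstituted alkene through the spiro transition state under reagent control to the (R,R)-epoxide, which places the C5–O bond on the face opposite to the one the peroxide must finally occupy.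

Step 13
Reactants: 23 (2R)-2-methyl-2-({(2R,3R)-2-methyl-3-[(2S,4R)-4-methyl-12-phenyldodecan-2-yl]oxiran-2-yl}methyl)oxetane
Product: 25 (1R,2S,4R)-1-[(3S,5S)-5-(2-hydroxyethyl)-3,5-dimethyl-1,2-dioxolan-3-yl]-2,4-dimethyl-12-phenyldodecan-1-ol, via hydroperoxy alcohol 24 (not isolated)
Conditions: H2O2 (anhydrous, in Et2O, 1.2 equiv), H3PMo12O40 (5 mol %), Et2O, 0 °C to rt, high dilution
Reagents that add atoms: hydrogen peroxide, OO
Why: Molybdenum-catalysed perhydrolysis of the trisubstituted epoxide should place OOH on the tertiary carbon C5 with inversion, and the hydroperoxide then opens the activated 2,2-disubstituted oxetane at C3 in a 5-exo-tet closure, again with inversion (intramolecular hydroperoxide–oxetane alkylation), so both ring centres arise stereospecifically from the configurations set in steps 7 and 12.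

Step 14
Reactants: 25 (1R,2S,4R)-1-[(3S,5S)-5-(2-hydroxyethyl)-3,5-dimethyl-1,2-dioxolan-3-yl]-2,4-dimethyl-12-phenyldodecan-1-ol
Product: 26 (1R,2S,4R)-1-[(3S,5S)-5-[2-(tert-butyldimethylsilyloxy)ethyl]-3,5-dimethyl-1,2-dioxolan-3-yl]-2,4-dimethyl-12-phenyldodecan-1-ol
Conditions: t-BuMe2SiCl, imidazole, CH2Cl2, 0 °C
Reagents that add atoms: tert-butyldimethylsilyl chloride, CC(C)(C)[Si](C)(C)Cl
Why: Silylation should be selective for the primary hydroxyl because the secondary one lies between the quaternary ring carbon and the branched C2'.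

Step 15
Reactants: 26 (1R,2S,4R)-1-[(3S,5S)-5-[2-(tert-butyldimethylsilyloxy)ethyl]-3,5-dimethyl-1,2-dioxolan-3-yl]-2,4-dimethyl-12-phenyldodecan-1-ol
Product: 27 O-phenyl thionocarbonate of 26 at the C1' oxygen
Conditions: PhOC(S)Cl, pyridine, 4-(dimethylamino)pyridine, CH2Cl2, rt
Reagents that add atoms: O-phenyl chlorothionoformate, S=C(Cl)Oc1ccccc1
Why: Thionocarbonate formation by acyl transfer avoids a free alkoxide (which could fragment the β-peroxy alcohol) and prepares the secondary alcohol for Barton–McCombie deoxygenation.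

Step 16
Reactants: 27 O-phenyl thionocarbonate of 26 at the C1' oxygen
Product: 28 tert-butyl(2-{(3S,5R)-5-[(2S,4R)-2,4-dimethyl-12-phenyldodecyl]-3,5-dimethyl-1,2-dioxolan-3-yl}ethoxy)dimethylsilane
Conditions: Bu3SnH (excess, high concentration), 2,2'-azobis(2-methylpropanenitrile), toluene, 80 °C
Reagents that add atoms: none
Why: Barton–McCombie deoxygenation: the secondary C1' radical should be quenched by concentrated Bu3SnH faster than it attacks the neighbouring O–O bond, as in tin hydride reductions of β-halo peroxides; the C1' centre disappears and no other centre is touched.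

Step 17
Reactants: 28 tert-butyl(2-{(3S,5R)-5-[(2S,4R)-2,4-dimethyl-12-phenyldodecyl]-3,5-dimethyl-1,2-dioxolan-3-yl}ethoxy)dimethylsilane
Product: 29 2-{(3R,5R)-5-[(2S,4R)-2,4-dimethyl-12-phenyldodecyl]-3,5-dimethyl-1,2-dioxolan-3-yl}acetic acid (target)
Conditions: CrO3, H2SO4, H2O, acetone, 0 °C
Reagents that add atoms: water, O
Why: Jones oxidation cleaves the primary silyl ether under the acidic conditions and oxidises the alcohol through the aldehyde hydrate to the acid; the fully substituted dialkyl peroxide has no α-hydrogen and should tolerate chromic acid.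

**Compound list**

1 | (8-bromooctyl)benzene | BrCCCCCCCCc1ccccc1 | starting material
2 | 4,4,5,5-tetramethyl-2-(8-phenyloctyl)-1,3,2-dioxaborolane | CC1(C)OB(CCCCCCCCc2ccccc2)OC1(C)C | intermediate
3 | lithium [(1S)-1-(2,4,6-triisopropylbenzoyloxy)ethyl](8-phenyloctyl)(pinacolato)borate | [Li+].C[C@@H](OC(=O)c1c(C(C)C)cc(C(C)C)cc1C(C)C)[B-]1(CCCCCCCCc2ccccc2)OC(C)(C)C(C)(C)O1 | intermediate
4 | 4,4,5,5-tetramethyl-2-[(2R)-10-phenyldecan-2-yl]-1,3,2-dioxaborolane | C[C@H](CCCCCCCCc1ccccc1)B1OC(C)(C)C(C)(C)O1 | intermediate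
5 | lithium (chloromethyl)[(2R)-10-phenyldecan-2-yl](pinacolato)borate | [Li+].C[C@H](CCCCCCCCc1ccccc1)[B-]1(CCl)OC(C)(C)C(C)(C)O1 | intermediate
6 | 4,4,5,5-tetramethyl-2-[(2S)-2-methyl-10-phenyldecyl]-1,3,2-dioxaborolane | C[C@H](CCCCCCCCc1ccccc1)CB1OC(C)(C)C(C)(C)O1 | intermediate
7 | lithium [(2S)-2-methyl-10-phenyldecyl][(1R)-1-(2,4,6-triisopropylbenzoyloxy)ethyl](pinacolato)borate | [Li+].C[C@H](CCCCCCCCc1ccccc1)C[B-]1([C@H](C)OC(=O)c2c(C(C)C)cc(C(C)C)cc2C(C)C)OC(C)(C)C(C)(C)O1 | intermediate
8 | 4,4,5,5-tetramethyl-2-[(2S,4R)-4-methyl-12-phenyldodecan-2-yl]-1,3,2-dioxaborolane (fragment B) | C[C@H](CCCCCCCCc1ccccc1)C[C@H](C)B1OC(C)(C)C(C)(C)O1 | intermediate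
9 | (2E)-4-chloro-3-methylbut-2-en-1-yl acetate | CC(=O)OC/C=C(\C)CCl | starting material
10 | (2E)-3-methyl-6-(trimethylsilyl)hex-2-en-5-yn-1-yl acetate | CC(=O)OC/C=C(\C)CC#C[Si](C)(C)C | intermediate
11 | (2E)-3-methylhex-2-en-5-yn-1-ol | OC/C=C(\C)CC#C | intermediate
12 | [(2S,3S)-3-methyl-3-(prop-2-yn-1-yl)oxiran-2-yl]methanol | C#CC[C@]1(C)O[C@H]1CO | intermediate
13 | (3S)-3-methylhex-5-yne-1,3-diol | C#CC[C@](C)(O)CCO | intermediate
14 | (E)-alkenylalane: bis(dimethylaluminium) alkoxide of 13 with methyl on C5 and dimethylaluminium on C6 | C[Al](C)/C=C(\C)C[C@](C)(O[Al](C)C)CCO[Al](C)C | intermediate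
15 | (3S,5E)-6-iodo-3,5-dimethylhex-5-ene-1,3-diol | I/C=C(\C)C[C@](C)(O)CCO | intermediate
16 | (3S,5E)-3-hydroxy-6-iodo-3,5-dimethylhex-5-en-1-yl 4-methylbenzenesulfonate | I/C=C(\C)C[C@](C)(O)CCOS(=O)(=O)c1ccc(C)cc1 | intermediate
17 | (2S)-2-[(2E)-3-iodo-2-methylprop-2-en-1-yl]-2-methyloxetane (fragment A) | I/C=C(\C)C[C@@]1(C)CCO1 | intermediate
18 | {(1E)-2-methyl-3-[(2S)-2-methyloxetan-2-yl]prop-1-en-1-yl}lithium | [Li]/C=C(\C)C[C@@]1(C)CCO1 | intermediate
19 | lithium alkenyl boronate: boron carries pinacol, the C2' alkyl group of 8 and the alkenyl group of 18 | [Li+].C[C@H](CCCCCCCCc1ccccc1)C[C@H](C)[B-]1(/C=C(\C)C[C@@]2(C)CCO2)OC(C)(C)C(C)(C)O1 | intermediate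
20 | β-(phenylselanyl) boronic ester: C2' on C1', selenium on C5, anti (one face isomer drawn; the other converges) | C[C@H](CCCCCCCCc1ccccc1)C[C@H](C)[C@H](B1OC(C)(C)C(C)(C)O1)[C@@](C)([Se]c1ccccc1)C[C@@]2(C)CCO2 | intermediate
21 | selenoxide of 20 | C[C@H](CCCCCCCCc1ccccc1)C[C@H](C)[C@H](B1OC(C)(C)C(C)(C)O1)[C@@](C)([Se](=O)c1ccccc1)C[C@@]2(C)CCO2 | intermediate
22 | (2S)-2-methyl-2-[(2E,4S,6R)-2,4,6-trimethyl-14-phenyltetradec-2-en-1-yl]oxetane | C[C@H](CCCCCCCCc1ccccc1)C[C@H](C)/C=C(\C)C[C@@]1(C)CCO1 | intermediate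
23 | (2R)-2-methyl-2-({(2R,3R)-2-methyl-3-[(2S,4R)-4-methyl-12-phenyldodecan-2-yl]oxiran-2-yl}methyl)oxetane | C[C@H](CCCCCCCCc1ccccc1)C[C@H](C)[C@H]1O[C@]1(C)C[C@@]2(C)CCO2 | intermediate
24 | (2R)-2-[(2S,3R,4S,6R)-2-hydroperoxy-3-hydroxy-2,4,6-trimethyl-14-phenyltetradecyl]-2-methyloxetane | C[C@H](CCCCCCCCc1ccccc1)C[C@H](C)[C@@H](O)[C@@](C)(OO)C[C@@]1(C)CCO1 | intermediate
25 | (1R,2S,4R)-1-[(3S,5S)-5-(2-hydroxyethyl)-3,5-dimethyl-1,2-dioxolan-3-yl]-2,4-dimethyl-12-phenyldodecan-1-ol | C[C@H](CCCCCCCCc1ccccc1)C[C@H](C)[C@@H](O)[C@]1(C)C[C@](C)(CCO)OO1 | intermediate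
26 | (1R,2S,4R)-1-[(3S,5S)-5-[2-(tert-butyldimethylsilyloxy)ethyl]-3,5-dimethyl-1,2-dioxolan-3-yl]-2,4-dimethyl-12-phenyldodecan-1-ol | C[C@H](CCCCCCCCc1ccccc1)C[C@H](C)[C@@H](O)[C@]1(C)C[C@](C)(CCO[Si](C)(C)C(C)(C)C)OO1 | intermediate
27 | O-phenyl thionocarbonate of 26 at the C1' oxygen | C[C@H](CCCCCCCCc1ccccc1)C[C@H](C)[C@@H](OC(=S)Oc1ccccc1)[C@]1(C)C[C@](C)(CCO[Si](C)(C)C(C)(C)C)OO1 | intermediate
28 | tert-butyl(2-{(3S,5R)-5-[(2S,4R)-2,4-dimethyl-12-phenyldodecyl]-3,5-dimethyl-1,2-dioxolan-3-yl}ethoxy)dimethylsilane | C[C@H](CCCCCCCCc1ccccc1)C[C@H](C)C[C@]1(C)C[C@](C)(CCO[Si](C)(C)C(C)(C)C)OO1 | intermediate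
29 | 2-{(3R,5R)-5-[(2S,4R)-2,4-dimethyl-12-phenyldodecyl]-3,5-dimethyl-1,2-dioxolan-3-yl}acetic acid | C[C@H](CCCCCCCCc1ccccc1)C[C@H](C)C[C@]1(C)C[C@](C)(CC(=O)O)OO1 | target

**Count and risks**

Total step count: 17. Longest linear sequence: 13 steps (steps 5 to 17).

Step 13. After the epoxide has opened, the new C1' hydroxyl may compete with the hydroperoxide for the oxetane (ether instead of peroxide ring), or the β-hydroxy hydroperoxide may undergo acid-induced C–C cleavage before it closes. The fallback sets out from 22 and returns at 25, with the order of the two ring openings reversed. The oxetane of 22 would first be opened with ethereal H2O2 and Me3SiOTf (cat.) at −78 °C to the hydroperoxy alcohol F1 (inversion at C3). Both hydroxylic groups would be silylated (Et3SiCl, imidazole) to the bis(triethylsilyl) derivative F2, and the alkene epoxidised as in step 12 to the epoxide F3. Desilylation with HF·pyridine and a trace of camphorsulfonic acid would then let the free hydroperoxide open the epoxide 5-exo at C5 to give 25.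

Step 16. The C1' radical sits next to the O–O bond and may attack it (oxirane formation and loss of the dioxolane) faster than it is reduced. The fallback sets out from 22 and returns at 29; it never places oxygen or a radical on C1', at the price of control at C5. Cobalt-catalysed hydrosilylperoxidation of 22 (Isayama–Mukaiyama reaction; Co(acac)2, O2, Et3SiH, ClCH2CH2Cl, rt) would give the C5 silyl peroxide F4 as both C5 epimers. HF·pyridine followed by Me3SiOTf (cat.) would free the hydroperoxide and let it open the oxetane; the (5R) epimer, the dioxolane ethanol F5, would be separated by chromatography and oxidised with CrO3/H2SO4 to 29.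

Step 11. The oxidative syn-elimination may be incomplete or may lose alkene geometry with the hindered selenide. The fallback sets out from 17 and 8 and returns at 28. The boronate 19 would be treated with I2 and then NaOMe (anti-elimination) to give the (Z)-alkene F6. Epoxidation with the enantiomeric ketone (from L-sorbose) should give the epoxide F7, which has the C5 configuration of 23 and the opposite one at C1'. The conditions of steps 13 to 15 would carry it to the diol F8, the silyl ether F9 and the thionocarbonate F10, and the radical reduction of step 16 removes the C1' centre and gives 28.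

**Further compounds**

F1 | step 13 | (3R,5E,7S,9R)-3-hydroperoxy-3,5,7,9-tetramethyl-17-phenylheptadec-5-en-1-ol | C[C@H](CCCCCCCCc1ccccc1)C[C@H](C)/C=C(\C)C[C@](C)(CCO)OO
F2 | step 13 | bis(triethylsilyl) derivative of F1 (silyl ether and silyl peroxide) | C[C@H](CCCCCCCCc1ccccc1)C[C@H](C)/C=C(\C)C[C@](C)(CCO[Si](CC)(CC)CC)OO[Si](CC)(CC)CC
F3 | step 13 | (5R,6R)-epoxide of F2 | C[C@H](CCCCCCCCc1ccccc1)C[C@H](C)[C@H]1O[C@]1(C)C[C@](C)(CCO[Si](CC)(CC)CC)OO[Si](CC)(CC)CC
F4 | step 16 | C5 triethylsilyl peroxide from 22 (Markovnikov adduct, both C5 epimers) | C[C@H](CCCCCCCCc1ccccc1)C[C@H](C)CC(C)(OO[Si](CC)(CC)CC)C[C@@]1(C)CCO1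
F5 | step 16 | 2-{(3S,5R)-5-[(2S,4R)-2,4-dimethyl-12-phenyldodecyl]-3,5-dimethyl-1,2-dioxolan-3-yl}ethan-1-ol | C[C@H](CCCCCCCCc1ccccc1)C[C@H](C)C[C@]1(C)C[C@](C)(CCO)OO1
F6 | step 11 | (2Z)-isomer of 22 | C[C@H](CCCCCCCCc1ccccc1)C[C@H](C)/C=C(/C)C[C@@]1(C)CCO1
F7 | step 11 | (2R,3S)-epoxide, the C1' epimer of 23 | C[C@H](CCCCCCCCc1ccccc1)C[C@H](C)[C@@H]1O[C@]1(C)C[C@@]2(C)CCO2
F8 | step 11 | C1' epimer of 25 | C[C@H](CCCCCCCCc1ccccc1)C[C@H](C)[C@H](O)[C@]1(C)C[C@](C)(CCO)OO1
F9 | step 11 | C1' epimer of 26 | C[C@H](CCCCCCCCc1ccccc1)C[C@H](C)[C@H](O)[C@]1(C)C[C@](C)(CCO[Si](C)(C)C(C)(C)C)OO1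
F10 | step 11 | C1' epimer of 27 | C[C@H](CCCCCCCCc1ccccc1)C[C@H](C)[C@H](OC(=S)Oc1ccccc1)[C@]1(C)C[C@](C)(CCO[Si](C)(C)C(C)(C)C)OO1
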